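**Strategy.** The carbocyclic core is a bicyclo[2.2.2]oct-2-ene whose C(Me)=CH bridge is the retron of a Diels–Alder reaction. The six-membered ring built from the two bridgehead CH, the lactone α- and β-carbons (shared with the δ-lactone) and the CH2–CH(iPr) bridge is therefore cut at both bridgehead–lactone bonds. In the forward sense one endo-selective, presumably biomimetic [4+2] cycloaddition of (R)-α-phellandrene to the enoate of (+)-altholactone closes this ring, forms two C–C bonds and sets four stereocentres. The precursor, the cis-fused furo[3,2-b]pyran-5-one altholactone, is made in four steps from (2S,3S)-3-phenylglycidol by alkoxyallylboration, 5-endo epoxide opening and ozonolysis/Z-Wittig lactonisation.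

Key step: step 5

Remark: atom labels follow altholactone numbering for 10 (O1, C2–Ph, C3–OH, C3a, O4, C5=O, C6, C7, C7a) and cyclohexa-1,3-diene numbering for 11 (C1H=C2(Me)–C3H=C4H–C5H(iPr)–C6H2); commercial 11 is assumed to be of high enantiomeric purity, any (S)-diene giving a separable diastereomeric adduct.

**Step 1**
Reactants: 1 (2S,3S)-3-phenylglycidol
Product: 2 (2R,3S)-3-phenyloxirane-2-carbaldehyde
Conditions: TEMPO (10 mol %), PhI(OAc)2 (1.1 equiv), CH2Cl2, 0 °C to rt
Reagents that add atoms: none
Why: The TEMPO/PhI(OAc)2 oxoammonium oxidation of a primary alcohol stops at the aldehyde under almost neutral conditions, so the trans-epoxide and both stereocentres should survive; the aldehyde is used crude.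

**Step 2**
Reactants: 2 (2R,3S)-3-phenyloxirane-2-carbaldehyde; 3 allyl methoxymethyl ether
Product: 5 (1R,2S)-2-(methoxymethoxy)-1-[(2S,3S)-3-phenyloxiran-2-yl]but-3-en-1-ol, via borinate ester 4 (not isolated)
Conditions: 3, s-BuLi, THF, −78 °C; (+)-Ipc2BOMe; BF3·OEt2; 2, −78 °C; then H2NCH2CH2OH, Et2O, rt
Reagents that add atoms: allyl methoxymethyl ether (3), C=CCOCOC
Why: Brown γ-alkoxyallylboration: the chelated (Z)-alkoxyallyl anion is borylated at its terminal carbon and adds through a chair Zimmerman–Traxler transition state, so the Z enol-ether geometry gives the syn (threo) C1/C2 pair, while the Ipc ligands derived from (−)-α-pinene direct attack to the Re face of the aldehyde and set C1 as R; the weak intrinsic facial bias of 2,3-epoxy aldehydes should leave the reagent in control, and the amine work-up avoids a Payne rearrangement.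

**Step 3**
Reactants: 5 (1R,2S)-2-(methoxymethoxy)-1-[(2S,3S)-3-phenyloxiran-2-yl]but-3-en-1-ol
Product: 6 (2R,3S,4S,5S)-2-phenyl-5-vinyloxolane-3,4-diol
Conditions: BF3·OEt2 (1.1 equiv), CH2Cl2, −78 to −20 °C; then MeOH, HCl (cat.), rt
Reagents that add atoms: none
Why: Lewis-acid-promoted 5-endo epoxide opening (dealkylative cycloetherification): the C2 acetal oxygen attacks the activated benzylic epoxide carbon anti to the breaking C–O bond, so that carbon is inverted (phenyl trans to the new 3-OH) while the other three centres are untouched, the oxonium ion sheds its methoxymethyl cation, and the acidic methanol stage removes any re-attached MOM residue as dimethoxymethane.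

**Step 4**
Reactants: 6 (2R,3S,4S,5S)-2-phenyl-5-vinyloxolane-3,4-diol; 7 methyl (triphenylphosphoranylidene)acetate
Product: 10 (+)-altholactone, via aldehyde 8 (not isolated), via Z-enoate 9 (not isolated)
Conditions: O3, CH2Cl2/MeOH, −78 °C; Me2S, −78 °C to rt; then 7 (2.5 equiv), MeOH, 0 °C to rt; then PPTS (cat.), CH2Cl2, rt
Reagents that add atoms: methyl (triphenylphosphoranylidene)acetate (7), COC(=O)C=P(c1ccccc1)(c1ccccc1)c1ccccc1
Why: Ozonolysis with reductive work-up gives the α-alkoxy aldehyde, whose Wittig reaction with the stabilised ylide in methanol is Z-selective for α-oxygenated aldehydes, and the Z-enoate can lactonise only onto the cis hydroxyl at C3a (the trans 3-OH cannot reach), no stereocentre being touched.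

**Step 5**
Reactants: 10 (+)-altholactone; 11 (R)-(−)-α-phellandrene
Product: 12 target compound (CNP0249919.1)
Conditions: neat 11 (10 equiv), BHT (cat.), sealed tube, 140 °C
Reagents that add atoms: (R)-(−)-α-phellandrene (11), CC1=CC[C@@H](C=C1)C(C)C
Why: Thermal, concerted but asynchronous normal-electron-demand [π4s+π2s] cycloaddition in which the s-cis-locked diene of 11 (HOMO) adds across the C6=C7 enoate of 10 (LUMO lowered by the lactone carbonyl and the allylic C7a–O bond), joining diene C1 to lactone C7 (β) and diene C4 to C6 (α). The closest known reaction type is the thermal Diels–Alder addition of α-phellandrene to cyclic enones, quinones and maleic anhydride, and of cyclic dienes to γ-oxygenated α,β-unsaturated δ-lactones. The new six-membered carbocycle closes by intermolecular suprafacial 1,4-addition of the dienophile to the termini of the existing cyclohexadiene, which turns that ring into the bicyclo[2.2.2]oct-2-ene. Of the four new stereocentres, the cis relationship of the two lactone carbons follows from the ring (Z) alkene, the two bridgeheads from approach of 10 to the diene face anti to the isopropyl group at C5, the absolute sense at C6/C7 from attack on the convex face of the cis-fused furopyranone anti to the C7a–O1 bond, and the placement of the lactone under the new C2=C3 bridge from the Alder endo rule. The step needs "para" regioselectivity, which the 2-methyl group secures by enlarging the HOMO coefficient at diene C1 so that it pairs with the β-carbon C7, the bulkier tetrahydrofuran-bearing end of the dienophile thereby also meeting the less hindered diene terminus. Excess diene and a radical inhibitor are meant to outpace diene isomerisation and dimerisation.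

**Compound list**
1 | (2S,3S)-3-phenylglycidol | OC[C@@H]1O[C@H]1c1ccccc1 | starting material
2 | (2R,3S)-3-phenyloxirane-2-carbaldehyde | O=C[C@@H]1O[C@H]1c1ccccc1 | intermediate
3 | allyl methoxymethyl ether (3-(methoxymethoxy)prop-1-ene) | C=CCOCOC | starting material
4 | O-diisopinocampheylboryl (borinate) ester of 5, Ipc groups from (−)-α-pinene | C=C[C@H](OCOC)[C@@H](OB([C@H]2C[C@H]3C[C@@H]([C@@H]2C)C3(C)C)[C@H]2C[C@H]3C[C@@H]([C@@H]2C)C3(C)C)[C@@H]1O[C@H]1c1ccccc1 | intermediate
5 | (1R,2S)-2-(methoxymethoxy)-1-[(2S,3S)-3-phenyloxiran-2-yl]but-3-en-1-ol | C=C[C@H](OCOC)[C@@H](O)[C@@H]1O[C@H]1c1ccccc1 | intermediate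
6 | (2R,3S,4S,5S)-2-phenyl-5-vinyloxolane-3,4-diol | O[C@H]1[C@H](O)[C@@H](c2ccccc2)O[C@H]1C=C | intermediate
7 | methyl (triphenylphosphoranylidene)acetate | COC(=O)C=P(c1ccccc1)(c1ccccc1)c1ccccc1 | starting material
8 | (2R,3S,4S,5R)-3,4-dihydroxy-5-phenyloxolane-2-carbaldehyde | O[C@H]1[C@H](O)[C@@H](c2ccccc2)O[C@H]1C=O | intermediate
9 | methyl (2Z)-3-[(2S,3S,4S,5R)-3,4-dihydroxy-5-phenyloxolan-2-yl]prop-2-enoate | O[C@H]1[C@H](O)[C@@H](c2ccccc2)O[C@H]1/C=C\C(=O)OC | intermediate
10 | (+)-altholactone, (2R,3R,3aS,7aS)-3-hydroxy-2-phenyl-2,3,3a,7a-tetrahydro-5H-furo[3,2-b]pyran-5-one | O=C1O[C@H]2[C@H](O)[C@@H](c3ccccc3)O[C@H]2C=C1 | intermediate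
11 | (R)-(−)-α-phellandrene, (5R)-2-methyl-5-isopropylcyclohexa-1,3-diene | CC1=CC[C@@H](C=C1)C(C)C | starting material
12 | target: endo Diels–Alder adduct of 10 and 11; altholactone cis-fused through C6 and C7 to a 2-methyl-5-isopropylbicyclo[2.2.2]oct-2-ene, lactone carbonyl syn to the C=C bridge, isopropyl anti to the lactone bridge, CH(iPr) next to the bridgehead bonded to the lactone α-carbon | CC1=C[C@@H]2[C@@H]3C(=O)O[C@H]4[C@H](O)[C@@H](c5ccccc5)O[C@H]4[C@@H]3[C@H]1C[C@@H]2C(C)C | target

**Totals**
Total step count: 5. Longest linear sequence: 5 steps (1 → 2 → 5 → 6 → 10 → 12).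

**Steps most likely to fail**

Step 5. The cycloaddition may be too slow at temperatures the diene tolerates, so that 1,5-hydrogen shifts, dimerisation and aromatisation of the diene outrun it, and endo and regiocontrol may erode at high temperature. The fallback sets out from 10 and comes back at 12. Silylation of the 3-OH of 10 (TBSCl, imidazole, DMF) should give 3-O-(tert-butyldimethylsilyl)altholactone F1. A Lewis-acid-catalysed Diels–Alder reaction of F1 with 11 (Me2AlCl, CH2Cl2, −40 to 0 °C), in which carbonyl complexation lowers the dienophile LUMO and should sharpen endo and regioselectivity at low temperature, should give the 3-O-silyl ether of the adduct F2. HF·pyridine in THF then frees the hydroxyl to give 12.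

Step 3. The acetal oxygen may be too weak a nucleophile, so that the BF3-activated benzylic epoxide undergoes Meinwald rearrangement, ionises with loss of configuration at the benzylic carbon, or is opened by the terminal methoxy oxygen instead. The fallback sets out from 5 and comes back at 6. The MOM group is first removed under non-acidic conditions (TMSOTf, 2,2′-bipyridyl, CH2Cl2, 0 °C; then H2O) to give the free epoxy diol (1R,2S)-1-[(2S,3S)-3-phenyloxiran-2-yl]but-3-ene-1,2-diol F3. The ring is then closed by a classical hydroxy-epoxide 5-endo cyclisation with a free hydroxyl as nucleophile (CSA cat., CH2Cl2, 0 °C), which should give 6 with inversion at the benzylic carbon.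

Step 2. Reagent control may be insufficient in this doubly stereodifferentiating addition, giving poor facial selectivity at the carbinol carbon, and the epoxy aldehyde may epimerise or decompose before it reacts. The fallback sets out from 3 and comes back at 5. The same alkoxyallylboration (s-BuLi, (+)-Ipc2BOMe, BF3·OEt2, −78 °C; ethanolamine) is run on commercial (E)-cinnamaldehyde, which has no resident stereocentre. Through the diisopinocampheylborinate ester F4 it should give (1E,3S,4S)-4-(methoxymethoxy)-1-phenylhexa-1,5-dien-3-ol F5. A Shi epoxidation with the L-fructose-derived (ent-Shi) ketone (Oxone, K2CO3 buffer, MeCN/dimethoxymethane/H2O, 0 °C) then epoxidises the electron-rich trans-styryl alkene, not the vinyl group, under catalyst control to give the (S,S)-epoxide 5.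

**Further compounds**
F1 | step 5 | 3-O-(tert-butyldimethylsilyl)altholactone | O=C1O[C@H]2[C@H](O[Si](C)(C)C(C)(C)C)[C@@H](c3ccccc3)O[C@H]2C=C1
F2 | step 5 | 3-O-(tert-butyldimethylsilyl) ether of 12 | CC1=C[C@@H]2[C@@H]3C(=O)O[C@H]4[C@H](O[Si](C)(C)C(C)(C)C)[C@@H](c5ccccc5)O[C@H]4[C@@H]3[C@H]1C[C@@H]2C(C)C
F3 | step 3 | (1R,2S)-1-[(2S,3S)-3-phenyloxiran-2-yl]but-3-ene-1,2-diol | C=C[C@H](O)[C@@H](O)[C@@H]1O[C@H]1c1ccccc1
F4 | step 2 | O-diisopinocampheylboryl (borinate) ester of F5 | C=C[C@H](OCOC)[C@@H](OB([C@H]1C[C@H]2C[C@@H]([C@@H]1C)C2(C)C)[C@H]1C[C@H]2C[C@@H]([C@@H]1C)C2(C)C)/C=C/c1ccccc1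
F5 | step 2 | (1E,3S,4S)-4-(methoxymethoxy)-1-phenylhexa-1,5-dien-3-ol | C=C[C@H](OCOC)[C@@H](O)/C=C/c1ccccc1
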